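**Retrosynthetic overview**

1. Numbering (eudesmane): ring A = C1–C5/C10, ring B = C5–C10, C14 = methyl on C10, C15 = CH2O on C4, C11–C13 = acrylic acid unit on C7; β = face of C14.
2. Late disconnections: C12 tert-butyl ester; C15–O ester (Mitsunobu coupling with (Z)-p-coumaric acid 23); C4–C15 (Stille coupling on the C3=C4 enol triflate of a C4 ketone); C11=C13 (Mannich methylenation of a C7–CH2CO2t-Bu chain).
3. Key disconnection: ring B is cut into C9–C10–C5 (nitro ketone 3) and C6–C7–C8 (2-substituted acrolein 5); C8–C9 forms by nitro-Michael addition and C5–C6 by aldol condensation in one operation. Ring A is bought (3-methylcyclohexenone), ring B is formed second, the arene is bought.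
4. Enabling feature: in ring B, C9 and C5 are 1,3-related across the quaternary C10. C5 is α to C4, which can stay a ketone until C15 is attached, and C9 is a plain CH2 that can carry a temporary nitro group, so both are nucleophiles for the 1,3-dielectrophile C8=C7–C6H=O. The resulting C5=C6 enone lets hydrogen enter anti to C14 (trans ring fusion).
5. Stereocentres: C10 from an asymmetric nitromethane addition (step 1), C7 by equilibration in the enone (step 3), C5 by hydrogenation (step 4); the (Z)-alkene from a Still–Gennari olefination (step 9).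

Key step: step 3

Remark: tert-butyl 4-oxobutanoate 4 is taken as a purchasable aldehyde; α/β descriptors in the names refer to the eudesmane numbering given above.

**Route**

Step 1
Reactants: 1 3-methylcyclohex-2-en-1-one; 2 nitromethane
Product: 3 (S)-3-methyl-3-(nitromethyl)cyclohexan-1-one
Conditions: MeNO2 (10 equiv), 9-amino-9-deoxy-epi-cinchona primary amine (10 mol %, the pseudo-enantiomer that gives the S adduct), PhCO2H (20 mol %), PhMe, 50 °C, ca. 9 kbar
Reagents that add atoms: none
Why: Iminium-catalysed asymmetric Michael addition of nitromethane to the β-substituted enone, a known way to this quaternary γ-nitro ketone that is slow at ambient pressure and is therefore run under high pressure; the chiral primary amine shields one face of the iminium ion and so sets C10.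

Step 2
Reactants: 4 tert-butyl 4-oxobutanoate
Product: 5 tert-butyl 3-formylbut-3-enoate
Conditions: aq. CH2O (37 %), pyrrolidine (10 mol %), EtCO2H (10 mol %), i-PrOH, 45 °C
Reagents that add atoms: formaldehyde, C=O
Why: Organocatalytic Mannich condensation–elimination (α-methylenation of an aldehyde): the enamine of 4 adds to the formaldehyde-derived iminium ion and loss of pyrrolidine gives the 2-substituted acrolein, which is used at once because base can move its double bond into conjugation with the ester.

Step 3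
Reactants: 3 (S)-3-methyl-3-(nitromethyl)cyclohexan-1-one; 5 tert-butyl 3-formylbut-3-enoate
Product: 8 tert-butyl 2-(4a-methyl-4-nitro-8-oxo-2,3,4,4a,5,6,7,8-octahydronaphthalen-2-yl)acetate (C5=C6 enone; 7β side chain cis to the 10β methyl; both C9 nitro epimers), via Michael adduct 6 (not isolated), via aldol 7 (not isolated)
Conditions: Et3N (0.2 equiv), MeOH, 0 °C to rt; then KOH (2.5 equiv), rt to 45 °C; AcOH, 0 °C
Reagents that add atoms: none
Why: Et3N forms only the nitronate of 3, which adds to the CH2 terminus (C8) of enal 5 in a nitro-Michael addition to give keto aldehyde 6; KOH then enolises the C4 ketone, the C5 enolate attacks the C6 aldehyde, and E1cB loss of water from aldol 7 gives the conjugated C5=C6 enone, so the whole is a Robinson-type Michael/aldol-condensation annulation in its three-plus-three form. Ring B closes by a 6-(enolexo)-exo-trig aldol addition of C5 onto C6=O followed by dehydration. C10 is carried over from 3, and under KOH the nitro group is held as its nitronate, which cannot leave as a carbanion, so retro-Michael cleavage of C9–C10 and loss of configuration at C10 are blocked. C7 is epimerisable (α to the aldehyde before closure, γ to the enone afterwards through the dienolate) and should settle with the CH2CO2t-Bu group pseudo-equatorial, which is the β face because C14 is pseudo-axial on the half-chair of ring B; C9 stays a mixture and C5/C6 are sp2. The step needs selectivity between two aldol modes: attack of the aldehyde enolate (C7) on the C4 ketone gives a bridged bicyclo[3.3.1]nonane aldol that cannot dehydrate (bridgehead alkene) and reverts under hydroxide, and a C3 enolate cannot reach C6 in a six-membered ring, so only the C5/C6 closure is drained by irreversible dehydration. The tert-butyl ester is inert to KOH/MeOH and the cold acetic acid quench avoids a Nef reaction.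

Step 4
Reactants: 8 tert-butyl 2-(4a-methyl-4-nitro-8-oxo-2,3,4,4a,5,6,7,8-octahydronaphthalen-2-yl)acetate
Product: 9 tert-butyl 2-(4a-methyl-4-nitro-8-oxodecahydronaphthalen-2-yl)acetate (trans-fused: 5α-H, 10β-methyl; 7β side chain; both C9 epimers)
Conditions: H2 (1 atm), Pd/C (10 %), EtOAc, rt, stopped after one equivalent of H2
Reagents that add atoms: none
Why: Heterogeneous catalytic hydrogenation adds H2 syn to the C5=C6 enone from the α face, opposite the pseudo-axial C14 methyl that stands next to C5 (the bias that gives 5α products from steroidal 5-enes), so H5 ends trans to C14; the aliphatic nitro group is reduced much more slowly, any C7α epimer is separated here, and base and acid are avoided from now on because this trans ketone is only modestly favoured over its C5 epimer.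

Step 5
Reactants: 9 tert-butyl 2-(4a-methyl-4-nitro-8-oxodecahydronaphthalen-2-yl)acetate
Product: 10 tert-butyl 2-[(2R,4aR,8aR)-4a-methyl-8-oxodecahydronaphthalen-2-yl]acetate (5α-H, 7β side chain, 10β-methyl)
Conditions: Bu3SnH (5 equiv), AIBN (0.3 equiv), PhMe, 110 °C
Reagents that add atoms: none
Why: Radical denitration by a tin hydride chain: Bu3Sn• adds to a nitro oxygen, the C9–N bond breaks to the secondary C9 radical and Bu3SnH delivers hydrogen, and the neutral medium leaves the epimerisable C5 centre, the ketone and the ester alone.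

Step 6
Reactants: 10 tert-butyl 2-[(2R,4aR,8aR)-4a-methyl-8-oxodecahydronaphthalen-2-yl]acetate
Product: 12 tert-butyl 2-[4a-methyl-8-(trifluoromethylsulfonyloxy)-1,2,3,4,4a,5,6,8a-octahydronaphthalen-2-yl]acetate (C3=C4 enol triflate; 5α-H, 7β, 10β-methyl), via potassium enolate 11 (not isolated)
Conditions: KN(SiMe3)2 (1.1 equiv), THF, −78 °C (ketone added to base); then PhNTf2, −78 to 0 °C
Reagents that add atoms: N-phenylbis(trifluoromethanesulfonimide), O=S(=O)(N(c1ccccc1)S(=O)(=O)C(F)(F)F)C(F)(F)F
Why: Kinetic enolate formation and O-triflation (enol triflate synthesis): the hindered amide base removes a C3 proton, not the C5 methine next to the quaternary C10 nor the less acidic ester CH2, and irreversible deprotonation at low temperature keeps H5 α.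

Step 7
Reactants: 12 tert-butyl 2-[4a-methyl-8-(trifluoromethylsulfonyloxy)-1,2,3,4,4a,5,6,8a-octahydronaphthalen-2-yl]acetate
Product: 16 tert-butyl 2-[4a-methyl-8-(trifluoromethylsulfonyloxy)-1,2,3,4,4a,5,6,8a-octahydronaphthalen-2-yl]prop-2-enoate (5α-H, 7β, 10β-methyl), via lithium enolate 13 (not isolated), via Mannich base 14 (not isolated), via ammonium iodide 15 (not isolated)
Conditions: LiN(i-Pr)2, THF, −78 °C; CH2=NMe2+ I−, −78 °C to rt; MeI, CH2Cl2, rt; DBU, rt
Reagents that add atoms: N,N-dimethylmethyleneiminium iodide, C=[N+](C)C.[I-]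
Why: α-Methylenation of an ester by Mannich alkylation of its lithium enolate with the preformed iminium salt, N-methylation and E1cB loss of trimethylamine; C7 is not acidic in substrate or product and the alkenyl triflate tolerates the amide base at −78 °C.

Step 8
Reactants: 16 tert-butyl 2-[4a-methyl-8-(trifluoromethylsulfonyloxy)-1,2,3,4,4a,5,6,8a-octahydronaphthalen-2-yl]prop-2-enoate
Product: 17 tert-butyl 2-[(2R,4aR,8aR)-8-(hydroxymethyl)-4a-methyl-1,2,3,4,4a,5,6,8a-octahydronaphthalen-2-yl]prop-2-enoate
Conditions: Bu3SnCH2OH, Pd(PPh3)4 (10 mol %), LiCl (3 equiv), 1,4-dioxane, 95 °C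
Reagents that add atoms: (tributylstannyl)methanol, CCCC[Sn](CCCC)(CCCC)CO
Why: Stille coupling of the cyclohexenyl triflate with the hydroxymethyl stannane (chloride stabilises the oxidative-addition complex of zerovalent palladium for the slow sp3 transfer) puts C15 on C4 at the alcohol oxidation level; with no base present a Heck reaction of the acrylate cannot turn over.

Step 9
Reactants: 18 4-(tert-butyldimethylsilyloxy)benzaldehyde; 19 methyl 2-[bis(2,2,2-trifluoroethoxy)phosphoryl]acetate
Product: 21 methyl (Z)-3-[4-(tert-butyldimethylsilyloxy)phenyl]prop-2-enoate, via phosphonate carbanion 20 (not isolated)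
Conditions: KN(SiMe3)2, 18-crown-6, THF, −78 °C
Reagents that add atoms: none
Why: Still–Gennari olefination: the trifluoroethyl phosphonate with a dissociated potassium counter-ion eliminates fast from the syn oxaphosphetane, so the kinetic (Z)-cinnamate should predominate.

Step 10
Reactants: 21 methyl (Z)-3-[4-(tert-butyldimethylsilyloxy)phenyl]prop-2-enoate
Product: 23 (Z)-3-(4-hydroxyphenyl)prop-2-enoic acid, via dilithium salt 22 (not isolated)
Conditions: LiOH (4 equiv), THF/H2O, 0 °C to rt, dark; then 1 M HCl to pH 3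
Reagents that add atoms: lithium hydroxide, [Li+].[OH-]
Why: Saponification with concomitant cleavage of the base-labile aryl silyl ether, run without heating and in the dark because the (Z)-phenolate isomerises photochemically.

Step 11
Reactants: 17 tert-butyl 2-[(2R,4aR,8aR)-8-(hydroxymethyl)-4a-methyl-1,2,3,4,4a,5,6,8a-octahydronaphthalen-2-yl]prop-2-enoate; 23 (Z)-3-(4-hydroxyphenyl)prop-2-enoic acid
Product: 24 tert-butyl 2-[(2R,4aR,8aR)-8-({[(2Z)-3-(4-hydroxyphenyl)prop-2-enoyl]oxy}methyl)-4a-methyl-1,2,3,4,4a,5,6,8a-octahydronaphthalen-2-yl]prop-2-enoate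
Conditions: PPh3, DIAD, THF, 0 °C to rt, dark
Reagents that add atoms: none
Why: Mitsunobu esterification: the primary allylic alcohol is activated as its alkoxyphosphonium ion and displaced (SN2) by the carboxylate, which is far more acidic than the phenol and so reacts chemoselectively, and the neutral conditions keep the (Z)-alkene.

Step 12
Reactants: 24 tert-butyl 2-[(2R,4aR,8aR)-8-({[(2Z)-3-(4-hydroxyphenyl)prop-2-enoyl]oxy}methyl)-4a-methyl-1,2,3,4,4a,5,6,8a-octahydronaphthalen-2-yl]prop-2-enoate
Product: 26 2-[(2R,4aR,8aR)-8-({[(2Z)-3-(4-hydroxyphenyl)prop-2-enoyl]oxy}methyl)-4a-methyl-1,2,3,4,4a,5,6,8a-octahydronaphthalen-2-yl]prop-2-enoic acid, via bis-silyl derivative 25 (not isolated)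
Conditions: Me3SiOTf (3 equiv), 2,6-lutidine (4 equiv), CH2Cl2, 0 °C; then aq. citric acid, THF, 0 °C
Reagents that add atoms: none
Why: Silyl triflate-mediated cleavage of the tert-butyl ester (O-silylation, loss of isobutene) under lutidine buffering, then hydrolysis of the silyl ester and aryl silyl ether on mild acidic work-up, should free the acid without ionising the allylic ester or isomerising the (Z)-enoate.

**Compound list**

1 | 3-methylcyclohex-2-en-1-one | CC1=CC(=O)CCC1 | starting material
2 | nitromethane | C[N+](=O)[O-] | starting material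
3 | (S)-3-methyl-3-(nitromethyl)cyclohexan-1-one | [O-][N+](=O)C[C@@]1(C)CCCC(=O)C1 | intermediate
4 | tert-butyl 4-oxobutanoate | CC(C)(C)OC(=O)CCC=O | starting material
5 | tert-butyl 3-formylbut-3-enoate | C=C(C=O)CC(=O)OC(C)(C)C | intermediate
6 | tert-butyl 3-formyl-5-[(1S)-1-methyl-3-oxocyclohexyl]-5-nitropentanoate (Michael adduct, epimers at chain C3 and C5) | O=CC(CC(=O)OC(C)(C)C)CC([N+](=O)[O-])[C@@]1(C)CCCC(=O)C1 | intermediate
7 | tert-butyl 2-(1-hydroxy-4a-methyl-4-nitro-8-oxodecahydronaphthalen-2-yl)acetate (aldol, 10β-methyl fixed, other centres mixed) | CC(C)(C)OC(=O)CC1CC([N+](=O)[O-])[C@@]2(C)CCCC(=O)C2C1O | intermediate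
8 | tert-butyl 2-(4a-methyl-4-nitro-8-oxo-2,3,4,4a,5,6,7,8-octahydronaphthalen-2-yl)acetate (C5=C6 enone, 7β side chain, 10β-methyl, C9 epimers) | CC(C)(C)OC(=O)C[C@@H]1CC([N+](=O)[O-])[C@@]2(C)CCCC(=O)C2=C1 | intermediate
9 | tert-butyl 2-(4a-methyl-4-nitro-8-oxodecahydronaphthalen-2-yl)acetate (trans-fused, 5α-H, 7β side chain, 10β-methyl, C9 epimers) | CC(C)(C)OC(=O)C[C@@H]1CC([N+](=O)[O-])[C@@]2(C)CCCC(=O)[C@@H]2C1 | intermediate
10 | tert-butyl 2-[(2R,4aR,8aR)-4a-methyl-8-oxodecahydronaphthalen-2-yl]acetate | CC(C)(C)OC(=O)C[C@@H]1CC[C@@]2(C)CCCC(=O)[C@@H]2C1 | intermediate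
11 | potassium C3=C4 enolate of 10 | CC(C)(C)OC(=O)C[C@@H]1CC[C@@]2(C)CCC=C([O-])[C@@H]2C1.[K+] | intermediate
12 | tert-butyl 2-[4a-methyl-8-(trifluoromethylsulfonyloxy)-1,2,3,4,4a,5,6,8a-octahydronaphthalen-2-yl]acetate (5α-H, 7β, 10β-methyl) | CC(C)(C)OC(=O)C[C@@H]1CC[C@@]2(C)CCC=C(OS(=O)(=O)C(F)(F)F)[C@@H]2C1 | intermediate
13 | lithium ester enolate of 12 | [Li+].[O-]C(OC(C)(C)C)=C[C@@H]1CC[C@@]2(C)CCC=C(OS(=O)(=O)C(F)(F)F)[C@@H]2C1 | intermediate
14 | tert-butyl 3-(dimethylamino)-2-[4a-methyl-8-(trifluoromethylsulfonyloxy)-1,2,3,4,4a,5,6,8a-octahydronaphthalen-2-yl]propanoate (Mannich base, C11 epimers) | CN(C)CC(C(=O)OC(C)(C)C)[C@@H]1CC[C@@]2(C)CCC=C(OS(=O)(=O)C(F)(F)F)[C@@H]2C1 | intermediate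
15 | trimethylammonium iodide of 14 | C[N+](C)(C)CC(C(=O)OC(C)(C)C)[C@@H]1CC[C@@]2(C)CCC=C(OS(=O)(=O)C(F)(F)F)[C@@H]2C1.[I-] | intermediate
16 | tert-butyl 2-[4a-methyl-8-(trifluoromethylsulfonyloxy)-1,2,3,4,4a,5,6,8a-octahydronaphthalen-2-yl]prop-2-enoate (5α-H, 7β, 10β-methyl) | C=C(C(=O)OC(C)(C)C)[C@@H]1CC[C@@]2(C)CCC=C(OS(=O)(=O)C(F)(F)F)[C@@H]2C1 | intermediate
17 | tert-butyl 2-[(2R,4aR,8aR)-8-(hydroxymethyl)-4a-methyl-1,2,3,4,4a,5,6,8a-octahydronaphthalen-2-yl]prop-2-enoate | C=C(C(=O)OC(C)(C)C)[C@@H]1CC[C@@]2(C)CCC=C(CO)[C@@H]2C1 | intermediate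
18 | 4-(tert-butyldimethylsilyloxy)benzaldehyde | O=Cc1ccc(O[Si](C)(C)C(C)(C)C)cc1 | starting material
19 | methyl 2-[bis(2,2,2-trifluoroethoxy)phosphoryl]acetate | COC(=O)CP(=O)(OCC(F)(F)F)OCC(F)(F)F | starting material
20 | potassium salt of the carbanion of 19 | [K+].COC(=O)[CH-]P(=O)(OCC(F)(F)F)OCC(F)(F)F | intermediate
21 | methyl (Z)-3-[4-(tert-butyldimethylsilyloxy)phenyl]prop-2-enoate | COC(=O)/C=C\c1ccc(O[Si](C)(C)C(C)(C)C)cc1 | intermediate
22 | dilithium (Z)-3-(4-oxidophenyl)prop-2-enoate | [Li+].[Li+].[O-]C(=O)/C=C\c1ccc([O-])cc1 | intermediate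
23 | (Z)-3-(4-hydroxyphenyl)prop-2-enoic acid | OC(=O)/C=C\c1ccc(O)cc1 | intermediate
24 | tert-butyl 2-[(2R,4aR,8aR)-8-({[(2Z)-3-(4-hydroxyphenyl)prop-2-enoyl]oxy}methyl)-4a-methyl-1,2,3,4,4a,5,6,8a-octahydronaphthalen-2-yl]prop-2-enoate | C=C(C(=O)OC(C)(C)C)[C@@H]1CC[C@@]2(C)CCC=C(COC(=O)/C=C\c3ccc(O)cc3)[C@@H]2C1 | intermediate
25 | trimethylsilyl ester and aryl trimethylsilyl ether of 26 | C=C(C(=O)O[Si](C)(C)C)[C@@H]1CC[C@@]2(C)CCC=C(COC(=O)/C=C\c3ccc(O[Si](C)(C)C)cc3)[C@@H]2C1 | intermediate
26 | 2-[(2R,4aR,8aR)-8-({[(2Z)-3-(4-hydroxyphenyl)prop-2-enoyl]oxy}methyl)-4a-methyl-1,2,3,4,4a,5,6,8a-octahydronaphthalen-2-yl]prop-2-enoic acid | C=C(C(=O)O)[C@@H]1CC[C@@]2(C)CCC=C(COC(=O)/C=C\c3ccc(O)cc3)[C@@H]2C1 | target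

**Step count**

Total: 12 steps. Longest linear sequence: 9 steps (1, 3, 4, 5, 6, 7, 8, 11, 12).

**Steps most likely to fail**

Step 3. The aldehyde enolate may close onto the C4 ketone faster than the bridged aldol reverts, base may move the double bond of 5 into conjugation before the Michael addition, and equilibration at C7 may stay incomplete. The fallback sets out from 3 and 4. Aldehyde 4 is condensed with Me2NCH(OMe)2 to the vinylogous formamide tert-butyl 4-(dimethylamino)-3-formylbut-3-enoate F1, which has neither an enolisable aldehyde α-hydrogen nor a double bond that can migrate. With 3 under piperidinium acetate in hot EtOH the nitronate should displace dimethylamine at the β-carbon (addition–elimination), and the C5/C6 aldol condensation should then give the dienone tert-butyl 2-(4a-methyl-4-nitro-8-oxo-4,4a,5,6,7,8-hexahydronaphthalen-2-yl)acetate F2 (C5=C6 and C7=C8). Hydrogenation of both double bonds from the α face (H2, Pd/C) would set C5 and C7 by the same shielding of C14 and comes back to the route at 9.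

Step 5. Homolysis of the secondary C9–NO2 bond may be slow, so that the chain stalls and starting material is recovered. The fallback sets out from 9. NaBH4 (MeOH, 0 °C) reduces the C4 ketone to the nitro alcohol tert-butyl 2-(8-hydroxy-4a-methyl-4-nitrodecahydronaphthalen-2-yl)acetate F3, so that the amine to come cannot condense onto C4. NiCl2·6H2O/NaBH4 then reduces the nitro group to the amino alcohol tert-butyl 2-(4-amino-8-hydroxy-4a-methyldecahydronaphthalen-2-yl)acetate F4. The primary amine is excised with the anomeric amide N-(benzyloxy)-N-(pivaloyloxy)-4-(trifluoromethyl)benzamide (isodiazene, loss of N2) to give the alcohol tert-butyl 2-(8-hydroxy-4a-methyldecahydronaphthalen-2-yl)acetate F5. Dess–Martin oxidation returns ketone 10 without touching C5.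

Step 8. Transfer of the sp3 hydroxymethyl group from tin to palladium may be slow at the hindered alkenyl triflate, so that triflate reduction or hydrolysis and thermal polymerisation of the acrylate compete. The fallback sets out from 16. Palladium-catalysed formylation of the triflate (Pd(OAc)2, dppp, CO, Et3SiH, Et3N, DMF, 70 °C) gives the enal tert-butyl 2-(8-formyl-4a-methyl-1,2,3,4,4a,5,6,8a-octahydronaphthalen-2-yl)prop-2-enoate F6, and Luche reduction (NaBH4, CeCl3·7H2O, MeOH, −40 °C) of the aldehyde alone comes back to the route at 17.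

**Further compounds**

F1 | step 3 | tert-butyl 4-(dimethylamino)-3-formylbut-3-enoate | CN(C)C=C(C=O)CC(=O)OC(C)(C)C
F2 | step 3 | tert-butyl 2-(4a-methyl-4-nitro-8-oxo-4,4a,5,6,7,8-hexahydronaphthalen-2-yl)acetate (10β-methyl, C9 epimers) | CC(C)(C)OC(=O)CC1=CC([N+](=O)[O-])[C@@]2(C)CCCC(=O)C2=C1
F3 | step 5 | tert-butyl 2-(8-hydroxy-4a-methyl-4-nitrodecahydronaphthalen-2-yl)acetate (5α-H, 7β, 10β-methyl; C4 and C9 epimers) | CC(C)(C)OC(=O)C[C@@H]1CC([N+](=O)[O-])[C@@]2(C)CCCC(O)[C@@H]2C1
F4 | step 5 | tert-butyl 2-(4-amino-8-hydroxy-4a-methyldecahydronaphthalen-2-yl)acetate (5α-H, 7β, 10β-methyl; C4 and C9 epimers) | CC(C)(C)OC(=O)C[C@@H]1CC(N)[C@@]2(C)CCCC(O)[C@@H]2C1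
F5 | step 5 | tert-butyl 2-(8-hydroxy-4a-methyldecahydronaphthalen-2-yl)acetate (5α-H, 7β, 10β-methyl; C4 epimers) | CC(C)(C)OC(=O)C[C@@H]1CC[C@@]2(C)CCCC(O)[C@@H]2C1
F6 | step 8 | tert-butyl 2-(8-formyl-4a-methyl-1,2,3,4,4a,5,6,8a-octahydronaphthalen-2-yl)prop-2-enoate (5α-H, 7β, 10β-methyl) | C=C(C(=O)OC(C)(C)C)[C@@H]1CC[C@@]2(C)CCC=C(C=O)[C@@H]2C1
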